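## Structural features

The target is an isoflavan: a chroman (benzo ring A fused to the dihydropyran ring C) that carries ring B on C3. C3 is the only stereocentre (R); it is a tertiary benzylic carbon flanked by two methylene groups (C2 and C4), so no neighbouring stereocentre or functional group is available to steer its formation. Ring A is fully differentiated, with OMe at C5, OH at C7 and CHO at C8 (a hydrogen-bonded salicylaldehyde), so C8 must be told apart from C6 and O7 from O5. Ring B is a 2′,4′-dihydroxyphenyl ring with a prenyl group at C3′, between the two phenols. The fragile elements are the prenyl alkene (hydrogenation, ionic reduction, electrophiles and, above all, acid-promoted cyclisation onto either ortho phenol), the electron-rich aldehyde, and C3 whenever an intermediate places it next to a carbonyl group. The real difficulty is threefold: the isolated C3 centre, the regiochemistry of ring A, and a protecting-group plan that lets the prenylated resorcinol survive to the end. The key step uses the fact that C2–C3–C4 with ring B on the central carbon is a 2-arylacrolein, while C4a and O1 of ring A are the ortho carbon and the hydroxyl oxygen of a phloroglucinol-type phenol; joining the two forms C4–C4a and O1–C2 and creates C3.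

## Logic of the disconnections

19 ⇒ 18. The two O–CH2OCH3 bonds on ring B are cut last. Keeping both ring B phenols as acetals is what allows the aryl metalations, the phenoxide chemistry on ring A and the dehydrative ring closure. The forward step must use an acid too weak to protonate the trisubstituted alkene.

18 ⇒ 17. The O7–H bond is traced back to O7–CH3. With O7 as a methyl ether, O5 and O7 become identical, so ring A can come from a symmetric phenol. The forward step must cleave only the methyl ether that chelates to the C8 carbonyl.

17 ⇒ 16. The O1–C2 ether bond is cut to a phenol and a primary alcohol. The closure takes place at a CH2 group and does not touch C3. The forward step needs the phenol to be the only acidic hydroxyl.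

16 ⇒ 14. The C8–CHO bond is cut while O1 is still a free phenol. At that stage the future C8 is the only free ortho position, so a phenoxide-directed formylation cannot reach C6. This replaces electrophilic formylation of the closed chroman, where C6 and C8 are electronically alike and the medium is acidic. The forward step must tolerate the primary alcohol.

14 ⇒ 13. C2 is raised from the alcohol to the lactol level. Hydride reduction is preferred to ionic deoxygenation of the lactol, because a silane with a Lewis acid would reduce the prenyl alkene and strip the acetals. The forward step must reduce faster than the open-chain aldehyde enolises.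

13 ⇒ 10 + 11. C4–C4a and O1–C2 are cut together. The pair is kept as it stands. 11 is purchased and symmetric, so both ortho carbons give the same product and O5 and O7 start out identical; 10 carries ring B complete. The forward step must achieve ortho C-alkylation and face-selective protonation at C3 without harming the acetals.

10 ⇒ 9. The aldehyde is traced back to the allylic alcohol. 10 is prone to dimerise, whereas 9 can be stored and oxidised just before use. The forward step needs a neutral oxidant.

9 ⇒ 5 + 6. The bond between ring B and the central carbon of the three-carbon unit is cut as an sp2–sp2 cross-coupling. This reaches 10 in two steps from 5 and avoids an enolisable arylacetaldehyde and a hydroxyethylation, oxidation and methylenation sequence. By the symmetry of 5 both metalation sites are the same; the forward step must favour ring metalation over deprotonation of the benzylic–allylic CH2.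

5 ⇒ 2 + 3. The bond between C3′ and the prenyl CH2 is cut. The carbon between the two acetal oxygens is the most acidic ring position. The forward step must give substitution at the primary carbon of 3 without allylic transposition.

2 ⇒ 1. The two O–CH2OCH3 bonds are cut to the purchased diphenol.

## Other disconnections considered

Alternative 1: The cut runs through ring B: C1′–C2′, C2′–C3′, C4′–C5′ and C5′–C6′ would all be made in one operation on a preformed, enantiopure chroman. In the forward sense the enone diazo ketone A2 would be irradiated with the prenyl siloxyalkyne A3. Wolff rearrangement gives a vinylketene, [2+2] cycloaddition with the ynol ether gives a cyclobutenone, and 4π opening followed by 6π closure gives the resorcinol monosilyl ether A1.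
- In favour: the polarity of the ynol ether places the prenyl group exactly between the two oxygens, so no aryl metalation next to a benzylic–allylic CH2 is needed. The two ring B oxygens arrive differentiated, and the silyl group leaves with fluoride. On this point (no acid near the prenyl phenols at the end) A1 is better than the chosen plan. Four skeletal bonds form in one step, against two in step 5.
- Against: the stereocentre must exist before the key step, in an aliphatic 3-substituted chroman that needs its own asymmetric synthesis. In A2 it sits γ to the enone carbonyl and must survive base-mediated diazo transfer and the ketene intermediates. A3 needs a multi-step ynolate and silylation sequence, and its prenyl alkene can compete as a ketene or carbene acceptor. A1 still lacks the C8 carbon and has both ring A oxygens methylated; because O1 is already an ether, the phenoxide-directed C8 formylation of the chosen plan is no longer available.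
- Comparison: on structure A1 is the better answer for ring B but the worse one for ring A. On mechanism a pericyclic cascade creates no stereocentre, whereas step 5 creates C3 and ring C together. On step economy this route would need roughly half as many steps again as the chosen ten.

Alternative 2: The cut is C4–C4a and O1–C8a, so ring A is detached from a three-carbon unit that already carries ring B and the stereocentre. In the forward sense the aryl iodide A5 and the bromohydrin A6 would react under Pd(OAc)2, a triarylphosphine, norbornene and Cs2CO3. Zerovalent palladium adds to the C–I bond, norbornene inserts, ortho C–H palladation gives a palladacycle, and the alkyl bromide adds (tetravalent palladium) and is coupled to form C4–C4a. Norbornene is then extruded and the tethered alkoxide forms O1–C8a, giving A4.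
- In favour: ring A arrives complete, with the C8 carbon as a dioxolane and O7 as an acetal, so no late formylation and no demethylation are needed; one acid step would unveil everything. In the endgame A4 is clearly better than the chosen plan (one step against five). The stereocentre is not formed in the key step, so its purity does not depend on the annulation, which is also better in principle.
- Against: A6 needs a separate asymmetric synthesis (for example desymmetrisation of the corresponding prochiral diol) and A5 several regiocontrolled steps. In A6 the C–Br bond is β to a benzylic C–H, so under carbonate at the temperatures of norbornene-mediated catalysis loss of HBr to an achiral allylic alcohol and β-hydride elimination would compete. β-Branched primary bromides are poor partners, the ortho acetal crowds the palladacycle, and the prenyl alkene is a possible Heck acceptor. The final acid step exposes the prenyl phenols exactly as step 10 does (equal).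
- Comparison: on structure this is the most convergent of the four plans. On mechanism it exchanges mild organocatalysis for hot basic palladium chemistry on a base-sensitive electrophile. On step economy the short endgame is offset by the two elaborate coupling partners, so the total would probably not fall below that of the chosen plan.

Alternative 3: The cut is C3–C4 and O1–C2 at the lactone level. In the forward sense CsF would unmask an o-quinone methide from the silyl ether benzyl bromide A8, while a chiral triazolium-derived carbene converts the acyl imidazole A9 into an azolium enolate. Conjugate addition forms C3–C4 and acylation of the phenoxide forms O1–C2 and releases the carbene, giving the dihydrocoumarin A7.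
- In favour: the reaction class is established for acyl imidazoles and o-quinone methides. C3 would be set in a C–C bond-forming event, which is arguably a firmer control element than a protonation. The benzylic carbon of A8 fixes the ring A regiochemistry, so no ortho/para question arises; on this point A7 is better than the chosen plan. Ring C forms in one catalytic step (equal), and reduction of A7 would lead to 14, so the endgame is the same (equal).
- Against: A8 is an extremely electron-rich benzyl bromide that would need about four steps from 11 and is likely to ionise on handling. A9 needs the corresponding arylacetic acid, which is longer to reach than 10. The C3–H of A7 is α to both an aryl group and a lactone carbonyl and would be exposed to fluoride and carbene base, so loss of configuration is a real concern. The lactone needs a stronger hydride than the lactol.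
- Comparison: on structure both plans give the same ring C at neighbouring oxidation levels. On mechanism the alternative has the better precedent and the chosen plan the more stable partners. On step economy the alternative would be longer by roughly four to five steps.

Key step: step 5

Assumption (remark on the chemistry): the (S)-configured diamine salt is taken to deliver the proton to the enamine face that gives (3R); if the sense proves opposite, its enantiomer (from D-tert-leucine) is used and nothing else changes.

## Route

Step 1
Reactants: 1 resorcinol (benzene-1,3-diol)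
Product: 2 1,3-bis(methoxymethoxy)benzene
Conditions: NaH (2.4 equiv), MOMCl (2.4 equiv), DMF, 0 °C → rt
Reagents that add atoms: chloromethyl methyl ether (MOMCl), COCCl
Why: Williamson-type O-alkylation of both phenoxides; the MOM acetals direct both later metalations and are inert to the basic, reductive and organometallic steps that follow.

Step 2
Reactants: 2 1,3-bis(methoxymethoxy)benzene; 3 prenyl bromide (1-bromo-3-methylbut-2-ene)
Product: 5 1,3-bis(methoxymethoxy)-2-(3-methylbut-2-enyl)benzene, via 2,6-bis(methoxymethoxy)phenyllithium 4 (not isolated)
Conditions: n-BuLi (1.1 equiv), THF, 0 °C → rt; CuI (10 mol %), 3, −78 °C → rt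
Reagents that add atoms: none
Why: Directed ortho-metalation removes the proton flanked by both OMOM groups, the most acidic ring position; copper-mediated allylic substitution by the hindered aryl nucleophile takes place at the primary carbon of 3 and should give the linear prenyl arene.

Step 3
Reactants: 5 1,3-bis(methoxymethoxy)-2-(3-methylbut-2-enyl)benzene; 6 2-bromoprop-2-en-1-ol
Product: 9 2-[2,4-bis(methoxymethoxy)-3-(3-methylbut-2-enyl)phenyl]prop-2-en-1-ol, via ring B aryllithium 7 (not isolated), via lithium aryltrimethoxyborate 8 (not isolated)
Conditions: n-BuLi (1.15 equiv), TMEDA, THF, −20 → 0 °C; B(OMe)3, −78 °C → rt; 6, Pd(PPh3)4 (5 mol %), 2 M aq Na2CO3, 65 °C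
Reagents that add atoms: none
Why: A second directed ortho-metalation (the two remaining positions ortho to OMOM are equivalent by symmetry) is followed by borate formation and Suzuki–Miyaura coupling of the ate complex with the 1,1-disubstituted vinyl bromide; the basic conditions leave the acetals and the prenyl group untouched.

Step 4
Reactants: 9 2-[2,4-bis(methoxymethoxy)-3-(3-methylbut-2-enyl)phenyl]prop-2-en-1-ol
Product: 10 2-[2,4-bis(methoxymethoxy)-3-(3-methylbut-2-enyl)phenyl]prop-2-enal
Conditions: activated MnO2 (15 equiv), CH2Cl2, rt; filtered, concentrated cold, used at once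
Reagents that add atoms: none
Why: Chemoselective allylic alcohol oxidation on MnO2, neutral and heterogeneous, so neither the acetals nor the isolated prenyl alkene react; the enal is made fresh because 2-arylacroleins dimerise by hetero-Diels–Alder reaction on standing.

Step 5
Reactants: 10 2-[2,4-bis(methoxymethoxy)-3-(3-methylbut-2-enyl)phenyl]prop-2-enal; 11 3,5-dimethoxyphenol
Product: 13 (3R)-3-[2,4-bis(methoxymethoxy)-3-(3-methylbut-2-enyl)phenyl]-5,7-dimethoxychroman-2-ol (anomer mixture), via (2R)-hydroxy aldehyde 12 (not isolated)
Conditions: (S)-N1,N1-diethyl-3,3-dimethylbutane-1,2-diamine·TfOH (20 mol %), 11 (1.5 equiv), CHCl3–sat. aq NaCl, 0 °C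
Reagents that add atoms: none
Why: Proposed new method: the primary amine of the catalyst condenses with 10 to an α-aryl iminium ion, the ortho carbon of 11 adds to its terminal CH2 (Friedel–Crafts conjugate addition, C4–C4a), the resulting enamine is protonated at C3 by the tethered ammonium N–H, and hydrolysis releases 12, which closes to 13; the closest known reaction types are primary-amine-catalysed Friedel–Crafts addition to α-substituted acroleins with enantioselective enamine protonation, and amine-catalysed phenol–enal alkylation with hemiacetal closure to chroman-2-ols. Ring C closes by 6-exo-trig addition of the phenol oxygen to the aldehyde carbon (O1–C2), reversibly, so both anomers form. C3 is set in the protonation: the protonated tertiary amine is held on the enamine face opposite the tert-butyl group and delivers the proton intramolecularly, so the configuration of the catalyst fixes the face ((S)-catalyst proposed for 3R, the antipode being equally available). The anomeric centre C2 is left uncontrolled because step 6 erases it. The step needs ortho and not para C-alkylation of 11; hydrogen bonding of the phenol O–H to the catalyst salt places an ortho carbon over the iminium terminus, the two equivalent ortho carbons outnumber the single para carbon, which is more hindered between two methoxy groups, and only an ortho adduct can cyclise. Excess 11 limits a second alkylation of ring A, and lactol formation takes the α-aryl aldehyde out of the enamine and enol equilibria that would scramble C3. The ammonium triflate is too weak an acid to affect the MOM acetals or the prenyl alkene.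

Step 6
Reactants: 13 (3R)-3-[2,4-bis(methoxymethoxy)-3-(3-methylbut-2-enyl)phenyl]-5,7-dimethoxychroman-2-ol
Product: 14 (2R)-2-[2,4-bis(methoxymethoxy)-3-(3-methylbut-2-enyl)phenyl]-3-(2-hydroxy-4,6-dimethoxyphenyl)propan-1-ol
Conditions: NaBH4 (2 equiv), THF–EtOH, −20 → 0 °C, on the crude lactol without delay
Reagents that add atoms: none
Why: Borohydride reduction of a lactol: 13 stands in ring–chain equilibrium with its ring-opened hydroxy aldehyde tautomer (identical with 12), and hydride addition to that carbonyl drains the equilibrium towards the diol; at low temperature hydride addition should outrun enolisation of the α-aryl aldehyde, and after this step C3 is no longer next to a carbonyl group and is configurationally stable.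

Step 7
Reactants: 14 (2R)-2-[2,4-bis(methoxymethoxy)-3-(3-methylbut-2-enyl)phenyl]-3-(2-hydroxy-4,6-dimethoxyphenyl)propan-1-ol
Product: 16 3-{(2R)-2-[2,4-bis(methoxymethoxy)-3-(3-methylbut-2-enyl)phenyl]-3-hydroxypropyl}-2-hydroxy-4,6-dimethoxybenzaldehyde, via benzylic alcohol 15 (not isolated)
Conditions: MgCl2 (3 equiv), Et3N (6 equiv), (CH2O)n (6 equiv), THF, 65 °C; aq NH4Cl
Reagents that add atoms: formaldehyde (as paraformaldehyde), C=O
Why: Magnesium phenoxide ortho-formylation (Casnati–Skattebøl conditions): the phenoxide delivers formaldehyde through a chelate to the only free ortho carbon, the future C8, and the benzylic alkoxide is oxidised by a second formaldehyde by Oppenauer-type hydride transfer. The primary alcohol is not deprotonated by Et3N, and the medium is free of acid.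

Step 8
Reactants: 16 3-{(2R)-2-[2,4-bis(methoxymethoxy)-3-(3-methylbut-2-enyl)phenyl]-3-hydroxypropyl}-2-hydroxy-4,6-dimethoxybenzaldehyde
Product: 17 (3R)-3-[2,4-bis(methoxymethoxy)-3-(3-methylbut-2-enyl)phenyl]-5,7-dimethoxychroman-8-carbaldehyde
Conditions: PPh3 (1.5 equiv), DIAD (1.5 equiv), THF, 0 °C → rt
Reagents that add atoms: none
Why: Intramolecular Mitsunobu etherification: the salicylaldehyde-type phenol is the only acidic pronucleophile and displaces the activated primary alcohol in a 6-exo-tet closure at C2; C3 is not involved and keeps its configuration.

Step 9
Reactants: 17 (3R)-3-[2,4-bis(methoxymethoxy)-3-(3-methylbut-2-enyl)phenyl]-5,7-dimethoxychroman-8-carbaldehyde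
Product: 18 (3R)-3-[2,4-bis(methoxymethoxy)-3-(3-methylbut-2-enyl)phenyl]-7-hydroxy-5-methoxychroman-8-carbaldehyde
Conditions: MgI2·OEt2 (3 equiv), Et2O–toluene, 60 °C; aq NH4Cl/Na2S2O3
Reagents that add atoms: none
Why: Chelation-controlled demethylation: magnesium bridges the C8 carbonyl and O7, and iodide removes that methyl group by SN2 attack; the 5-OMe cannot chelate, and the ring oxygen O1 is protected by the far slower substitution at the β-branched ring carbon C2.

Step 10
Reactants: 18 (3R)-3-[2,4-bis(methoxymethoxy)-3-(3-methylbut-2-enyl)phenyl]-7-hydroxy-5-methoxychroman-8-carbaldehyde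
Product: 19 (3R)-3-[2,4-dihydroxy-3-(3-methylbut-2-enyl)phenyl]-7-hydroxy-5-methoxychroman-8-carbaldehyde (CNP0399843.1)
Conditions: 3 M aq HCl–MeOH (1:5), 35 °C, stopped at full conversion
Reagents that add atoms: none
Why: Acid-catalysed acetal solvolysis (MOM removal) through the oxocarbenium ion, which should proceed at an acidity below that needed to protonate the trisubstituted alkene; C3 carries no acidifying group and is not at risk.

## Compound list

1 | resorcinol (benzene-1,3-diol) | Oc1cccc(O)c1 | starting material
2 | 1,3-bis(methoxymethoxy)benzene | COCOc1cccc(OCOC)c1 | intermediate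
3 | prenyl bromide (1-bromo-3-methylbut-2-ene) | CC(C)=CCBr | starting material
4 | 2,6-bis(methoxymethoxy)phenyllithium | [Li]c1c(OCOC)cccc1OCOC | intermediate
5 | 1,3-bis(methoxymethoxy)-2-(3-methylbut-2-enyl)benzene | COCOc1cccc(OCOC)c1CC=C(C)C | intermediate
6 | 2-bromoprop-2-en-1-ol | C=C(Br)CO | starting material
7 | [2,4-bis(methoxymethoxy)-3-(3-methylbut-2-enyl)phenyl]lithium | [Li]c1ccc(OCOC)c(CC=C(C)C)c1OCOC | intermediate
8 | lithium [2,4-bis(methoxymethoxy)-3-(3-methylbut-2-enyl)phenyl]trimethoxyborate | [Li+].CO[B-](OC)(OC)c1ccc(OCOC)c(CC=C(C)C)c1OCOC | intermediate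
9 | 2-[2,4-bis(methoxymethoxy)-3-(3-methylbut-2-enyl)phenyl]prop-2-en-1-ol | C=C(CO)c1ccc(OCOC)c(CC=C(C)C)c1OCOC | intermediate
10 | 2-[2,4-bis(methoxymethoxy)-3-(3-methylbut-2-enyl)phenyl]prop-2-enal | C=C(C=O)c1ccc(OCOC)c(CC=C(C)C)c1OCOC | intermediate
11 | 3,5-dimethoxyphenol | COc1cc(O)cc(OC)c1 | starting material
12 | (2R)-2-[2,4-bis(methoxymethoxy)-3-(3-methylbut-2-enyl)phenyl]-3-(2-hydroxy-4,6-dimethoxyphenyl)propanal | COc1cc(OC)cc(O)c1C[C@H](c1ccc(OCOC)c(CC=C(C)C)c1OCOC)C=O | intermediate
13 | (3R)-3-[2,4-bis(methoxymethoxy)-3-(3-methylbut-2-enyl)phenyl]-5,7-dimethoxychroman-2-ol (anomer mixture) | COc1cc(OC)cc2c1C[C@H](c1ccc(OCOC)c(CC=C(C)C)c1OCOC)C(O)O2 | intermediate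
14 | (2R)-2-[2,4-bis(methoxymethoxy)-3-(3-methylbut-2-enyl)phenyl]-3-(2-hydroxy-4,6-dimethoxyphenyl)propan-1-ol | COc1cc(OC)cc(O)c1C[C@H](c1ccc(OCOC)c(CC=C(C)C)c1OCOC)CO | intermediate
15 | 2-{(2R)-2-[2,4-bis(methoxymethoxy)-3-(3-methylbut-2-enyl)phenyl]-3-hydroxypropyl}-6-(hydroxymethyl)-3,5-dimethoxyphenol | COc1cc(OC)c(CO)c(O)c1C[C@H](c1ccc(OCOC)c(CC=C(C)C)c1OCOC)CO | intermediate
16 | 3-{(2R)-2-[2,4-bis(methoxymethoxy)-3-(3-methylbut-2-enyl)phenyl]-3-hydroxypropyl}-2-hydroxy-4,6-dimethoxybenzaldehyde | COc1cc(OC)c(C=O)c(O)c1C[C@H](c1ccc(OCOC)c(CC=C(C)C)c1OCOC)CO | intermediate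
17 | (3R)-3-[2,4-bis(methoxymethoxy)-3-(3-methylbut-2-enyl)phenyl]-5,7-dimethoxychroman-8-carbaldehyde | COc1cc(OC)c(C=O)c2c1C[C@H](c1ccc(OCOC)c(CC=C(C)C)c1OCOC)CO2 | intermediate
18 | (3R)-3-[2,4-bis(methoxymethoxy)-3-(3-methylbut-2-enyl)phenyl]-7-hydroxy-5-methoxychroman-8-carbaldehyde | COc1cc(O)c(C=O)c2c1C[C@H](c1ccc(OCOC)c(CC=C(C)C)c1OCOC)CO2 | intermediate
19 | (3R)-3-[2,4-dihydroxy-3-(3-methylbut-2-enyl)phenyl]-7-hydroxy-5-methoxychroman-8-carbaldehyde (CNP0399843.1) | COc1cc(O)c(C=O)c2c1C[C@H](c1ccc(O)c(CC=C(C)C)c1O)CO2 | target

## Step count and least certain steps

Total: 10 steps. Longest linear sequence: 10 steps (1 → 19); 3, 6 and 11 are purchased.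

Step 5 (key step, new method). The most likely failure is poor facial selectivity in the protonation of the α-aryl enamine, together with erosion of configuration when the enamine re-forms from 12 before it closes to 13. α-Aryl enamines are conjugated and protonate reversibly, and the product aldehyde is itself a substrate for the amine. Next in likelihood are C-alkylation at the para carbon of 11 and a second alkylation of the still electron-rich ring A of 13. The fallback uses established reaction types only, with an Evans alkylation as the stereodefining step; it sets out from 5 and returns to the route at 14. 5 is metalated as in step 3 and the aryllithium is opened onto ethylene oxide to give 2-[2,4-bis(methoxymethoxy)-3-(3-methylbut-2-enyl)phenyl]ethanol F1. TEMPO/PhI(OAc)2 in MeCN–H2O oxidises this to [2,4-bis(methoxymethoxy)-3-(3-methylbut-2-enyl)phenyl]acetic acid F2. Activation with pivaloyl chloride/Et3N and acylation of N-lithiated (R)-4-benzyloxazolidin-2-one gives (4R)-4-benzyl-3-{[2,4-bis(methoxymethoxy)-3-(3-methylbut-2-enyl)phenyl]acetyl}oxazolidin-2-one F3. The ring A electrophile is made from purchased 2-hydroxy-4,6-dimethoxybenzaldehyde: allyl bromide/K2CO3 gives 2-(prop-2-enyloxy)-4,6-dimethoxybenzaldehyde F4, NaBH4 gives [2-(prop-2-enyloxy)-4,6-dimethoxyphenyl]methanol F5, and PBr3/pyridine at −20 °C gives 2-(bromomethyl)-1,5-dimethoxy-3-(prop-2-enyloxy)benzene F6, used at once. Alkylation of the sodium enolate of F3 (NaN(SiMe3)2, THF, −78 °C) with F6, on the face away from the benzyl group, should give (4R)-4-benzyl-3-{(2R)-3-[2-(prop-2-enyloxy)-4,6-dimethoxyphenyl]-2-[2,4-bis(methoxymethoxy)-3-(3-methylbut-2-enyl)phenyl]propanoyl}oxazolidin-2-one F7. LiBH4 (THF–MeOH) removes the auxiliary to give (2R)-3-[2-(prop-2-enyloxy)-4,6-dimethoxyphenyl]-2-[2,4-bis(methoxymethoxy)-3-(3-methylbut-2-enyl)phenyl]propan-1-ol F8, and Pd(PPh3)4/morpholine cleaves the allyl ether to give 14. The detour costs about seven extra operations.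

Step 3. The most likely failure is deprotonation at the doubly activated benzylic–allylic CH2 of the prenyl group in competition with ring metalation. Both are within reach of n-BuLi/TMEDA, and only the ring position is favoured by coordination to OMOM. The fallback sets out from 2 and returns at 7. Bromination with NBS (MeCN, 0 °C) gives 1-bromo-2,4-bis(methoxymethoxy)benzene F9. Deprotonation between the two OMOM groups with lithium 2,2,6,6-tetramethylpiperidide (THF, −78 °C) and CuI-catalysed prenylation with 3 give 1-bromo-2,4-bis(methoxymethoxy)-3-(3-methylbut-2-enyl)benzene F10. Bromine–lithium exchange with n-BuLi at −78 °C, which is faster than any deprotonation, then gives 7 regiospecifically, and borate formation and coupling follow as in step 3.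

Step 7. The most likely failure is over-reaction of the very electron-rich magnesium phenoxide: ionisation of the benzylic alkoxide 15 to an o-quinone methide and capture by a second arene instead of hydride transfer, or hemiformal formation at the primary alcohol. The fallback sets out from 14 and returns at 17, with the order of events reversed. Mitsunobu closure of 14 (PPh3, DIAD, THF) gives (3R)-3-[2,4-bis(methoxymethoxy)-3-(3-methylbut-2-enyl)phenyl]-5,7-dimethoxychroman F11. Vilsmeier–Haack formylation (POCl3, DMF, 0 °C; aq NaOAc) should then favour C8, the less hindered position next to the ring oxygen. This gives up the built-in regiocontrol, so a C6 isomer might have to be separated, and the acidic medium is a risk for the acetals.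

Step 10. The most likely failure is acid-promoted cyclisation of the prenyl group onto a freshly liberated 2′- or 4′-hydroxyl (Markovnikov hydroalkoxylation to a 2,2-dimethylchroman), which competes with acetal solvolysis once the phenols are free and acid is still present. The fallback sets out from 18 and returns at 19, and it avoids Brønsted acid altogether. Me3SiOTf/2,2′-bipyridyl (CH2Cl2, 0 °C) converts aryl MOM ethers by silyl exchange, through an N-(methoxymethyl)pyridinium salt, into aryl trimethylsilyl ethers, here (3R)-5-methoxy-7-(trimethylsilyloxy)-3-[3-(3-methylbut-2-enyl)-2,4-bis(trimethylsilyloxy)phenyl]chroman-8-carbaldehyde F12. Water or K2CO3/MeOH then hydrolyses F12 to 19 under neutral to basic conditions.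

## Further compounds

F1 | step 5 | 2-[2,4-bis(methoxymethoxy)-3-(3-methylbut-2-enyl)phenyl]ethanol | OCCc1ccc(OCOC)c(CC=C(C)C)c1OCOC
F2 | step 5 | [2,4-bis(methoxymethoxy)-3-(3-methylbut-2-enyl)phenyl]acetic acid | OC(=O)Cc1ccc(OCOC)c(CC=C(C)C)c1OCOC
F3 | step 5 | (4R)-4-benzyl-3-{[2,4-bis(methoxymethoxy)-3-(3-methylbut-2-enyl)phenyl]acetyl}oxazolidin-2-one | O=C1OC[C@@H](Cc2ccccc2)N1C(=O)Cc1ccc(OCOC)c(CC=C(C)C)c1OCOC
F4 | step 5 | 2-(prop-2-enyloxy)-4,6-dimethoxybenzaldehyde | C=CCOc1cc(OC)cc(OC)c1C=O
F5 | step 5 | [2-(prop-2-enyloxy)-4,6-dimethoxyphenyl]methanol | C=CCOc1cc(OC)cc(OC)c1CO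
F6 | step 5 | 2-(bromomethyl)-1,5-dimethoxy-3-(prop-2-enyloxy)benzene | C=CCOc1cc(OC)cc(OC)c1CBr
F7 | step 5 | (4R)-4-benzyl-3-{(2R)-3-[2-(prop-2-enyloxy)-4,6-dimethoxyphenyl]-2-[2,4-bis(methoxymethoxy)-3-(3-methylbut-2-enyl)phenyl]propanoyl}oxazolidin-2-one | O=C1OC[C@@H](Cc2ccccc2)N1C(=O)[C@H](Cc1c(OCC=C)cc(OC)cc1OC)c1ccc(OCOC)c(CC=C(C)C)c1OCOC
F8 | step 5 | (2R)-3-[2-(prop-2-enyloxy)-4,6-dimethoxyphenyl]-2-[2,4-bis(methoxymethoxy)-3-(3-methylbut-2-enyl)phenyl]propan-1-ol | C=CCOc1cc(OC)cc(OC)c1C[C@H](c1ccc(OCOC)c(CC=C(C)C)c1OCOC)CO
F9 | step 3 | 1-bromo-2,4-bis(methoxymethoxy)benzene | COCOc1ccc(Br)c(OCOC)c1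
F10 | step 3 | 1-bromo-2,4-bis(methoxymethoxy)-3-(3-methylbut-2-enyl)benzene | COCOc1ccc(Br)c(OCOC)c1CC=C(C)C
F11 | step 7 | (3R)-3-[2,4-bis(methoxymethoxy)-3-(3-methylbut-2-enyl)phenyl]-5,7-dimethoxychroman | COc1cc(OC)cc2c1C[C@H](c1ccc(OCOC)c(CC=C(C)C)c1OCOC)CO2
F12 | step 10 | (3R)-5-methoxy-7-(trimethylsilyloxy)-3-[3-(3-methylbut-2-enyl)-2,4-bis(trimethylsilyloxy)phenyl]chroman-8-carbaldehyde | COc1cc(O[Si](C)(C)C)c(C=O)c2c1C[C@H](c1ccc(O[Si](C)(C)C)c(CC=C(C)C)c1O[Si](C)(C)C)CO2
A1 | alternative 1 | 6-[(3R)-5,7-dimethoxychroman-3-yl]-2-(3-methylbut-2-enyl)-3-(triisopropylsilyloxy)phenol | COc1cc(OC)cc2c1C[C@H](c1ccc(O[Si](C(C)C)(C(C)C)C(C)C)c(CC=C(C)C)c1O)CO2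
A2 | alternative 1 | (3E)-1-diazo-4-[(3R)-5,7-dimethoxychroman-3-yl]but-3-en-2-one | COc1cc(OC)cc2c1C[C@H](/C=C/C(=O)C=[N+]=[N-])CO2
A3 | alternative 1 | triisopropyl[(5-methylhex-4-en-1-yn-1-yl)oxy]silane | CC(C)=CCC#CO[Si](C(C)C)(C(C)C)C(C)C
A4 | alternative 2 | 2-{(3R)-3-[2,4-bis(methoxymethoxy)-3-(3-methylbut-2-enyl)phenyl]-5-methoxy-7-(methoxymethoxy)chroman-8-yl}-1,3-dioxolane | COc1cc(OCOC)c(C3OCCO3)c2c1C[C@H](c1ccc(OCOC)c(CC=C(C)C)c1OCOC)CO2
A5 | alternative 2 | 2-[2-iodo-4-methoxy-6-(methoxymethoxy)phenyl]-1,3-dioxolane | COc1cc(I)c(C2OCCO2)c(OCOC)c1
A6 | alternative 2 | (2R)-3-bromo-2-[2,4-bis(methoxymethoxy)-3-(3-methylbut-2-enyl)phenyl]propan-1-ol | BrC[C@H](c1ccc(OCOC)c(CC=C(C)C)c1OCOC)CO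
A7 | alternative 3 | (3R)-3-[2,4-bis(methoxymethoxy)-3-(3-methylbut-2-enyl)phenyl]-5,7-dimethoxychroman-2-one | COc1cc(OC)cc2c1C[C@H](c1ccc(OCOC)c(CC=C(C)C)c1OCOC)C(=O)O2
A8 | alternative 3 | [2-(bromomethyl)-3,5-dimethoxyphenoxy](tert-butyl)dimethylsilane | COc1cc(OC)c(CBr)c(O[Si](C)(C)C(C)(C)C)c1
A9 | alternative 3 | 2-[2,4-bis(methoxymethoxy)-3-(3-methylbut-2-enyl)phenyl]-1-(imidazol-1-yl)ethanone | O=C(Cc1ccc(OCOC)c(CC=C(C)C)c1OCOC)n1ccnc1
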